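**Plan**
1. The last cut removes sixteen benzyl ethers; the next cut is the E6–F1 biaryl bond (Suzuki–Miyaura), giving a left pentacycle (rings A–E, triflate at E6) and a right tricycle (rings F–H, boronate at F1).
2. Right half: F6–O–G1 is cut (SNAr of the G1 phenol on a 2-fluorobenzaldehyde whose formyl carbon becomes F1). Ring H is then opened: its ether carbon H1 lies between the hydroxyl carbons H2 and H6, so cutting H1–H2 gives a 6-(ring G aryloxy)-3,5-dioxohexanoate in which H1 is the aryloxymethyl carbon between the C5 ketone and the ester carbon.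
3. Left half: cuts at D5–O–E1 (SNAr), B5–C6 (Pd arylation from a C6 bromide), D1–O–C5 (Ullmann at a C5 bromide), C4–O–D6 (SNAr on a symmetric 2-fluoroisophthalaldehyde), A–O–B1 (Chan–Lam) and B6–O–C1 (SNAr).
4. Forward order: ring H is closed on the ring G ether oxygen, then G–H becomes F–G–H. Ring C (from 2,3-dibromo-4,5-dihydroxybenzaldehyde) takes on ring B, ring A and ring D; the dioxin closes, ring E is added, the furan closes. The halves are joined and debenzylated.
5. Each phenol that must react at a doubly ortho-oxygenated carbon (G1, F1, C1, B1, D1/D5, E6) is made from a formyl group by Dakin oxidation, so no ether coupling needs a 2,6-dioxygenated aryl halide.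
6. Stereochemistry: there is no stereocentre; the E–F axis is formed without control.

Key step: step 10

Labels: ring atoms carry the ring letter and a number, with links A–O–B1, B6–O–C1 and B5–C6 (furan), C4–O–D6 and C5–O–D1 (dioxin), D5–O–E1, E6–F1, F6–O–G1, G6–O–H1. Bn = benzyl, MOM = methoxymethyl.
Assumption: the structure has no axial descriptor, so the tetra-ortho-oxygenated E6–F1 axis is taken as unresolved.

**Route**

Step 1
Reactants: 1 5-fluorobenzene-1,3-diol
Product: 2 1,3-bis(benzyloxy)-5-fluorobenzene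
Conditions: BnBr, K2CO3, DMF, 60 °C
Reagents that add atoms: benzyl bromide BrCc1ccccc1
Why: Williamson etherification of both phenols, with the unactivated aryl fluoride inert to carbonate.

Step 2
Reactants: 2 1,3-bis(benzyloxy)-5-fluorobenzene
Product: 4 2,4-bis(benzyloxy)-6-fluorobenzaldehyde, via aryl iminium chloride 3 (not isolated)
Conditions: POCl3, DMF, 0 → 60 °C; then H2O
Reagents that add atoms: N,N-dimethylformamide CN(C)C=O; water O
Why: Vilsmeier–Haack formylation should enter para to one benzyloxy group and next to the small fluorine rather than the crowded carbon between the two ethers, as is usual for 5-halo-resorcinol diethers.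

Step 3
Reactants: 2 1,3-bis(benzyloxy)-5-fluorobenzene
Product: 5 1,5-bis(benzyloxy)-2,4-dibromo-3-fluorobenzene
Conditions: NBS (2.05 equiv), MeCN, 0 → 25 °C, dark
Reagents that add atoms: N-bromosuccinimide O=C1CCC(=O)N1Br
Why: Electrophilic bromination of a resorcinol diether takes the two carbons that are para to one ether and ortho to the other (here the carbons flanking fluorine) before the hindered carbon between the ethers.

Step 4
Reactants: 5 1,5-bis(benzyloxy)-2,4-dibromo-3-fluorobenzene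
Product: 7 4,6-bis(benzyloxy)-2-fluorobenzene-1,3-dicarbaldehyde, via aryldilithium 6 (not isolated)
Conditions: n-BuLi (2.2 equiv), THF, −90 °C; DMF, −90 → 0 °C; aq. HCl
Reagents that add atoms: N,N-dimethylformamide CN(C)C=O
Why: Twofold bromine–lithium exchange and formylation with DMF is the standard entry to 4,6-dialkoxyisophthalaldehydes, and the low temperature keeps the lithium next to fluorine from eliminating LiF.

Step 5
Reactants: 8 2,4,6-trihydroxybenzaldehyde
Product: 9 2,4-bis(benzyloxy)-6-hydroxybenzaldehyde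
Conditions: BnBr (2.1 equiv), K2CO3, DMF, 25 °C
Reagents that add atoms: benzyl bromide BrCc1ccccc1
Why: Williamson etherification stops at the dibenzyl ether because the last hydroxyl is hydrogen-bonded to the formyl group and is the least nucleophilic.

Step 6
Reactants: 9 2,4-bis(benzyloxy)-6-hydroxybenzaldehyde; 10 methyl bromoacetate
Product: 11 methyl 2-[3,5-bis(benzyloxy)-2-formylphenoxy]acetate
Conditions: K2CO3, acetone, reflux
Reagents that add atoms: none
Why: Williamson alkylation of the chelated phenol sets the future G6–O–H1 ether, and the mild base in acetone avoids aldol closure to a benzofuran-2-carboxylate.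

Step 7
Reactants: 11 methyl 2-[3,5-bis(benzyloxy)-2-formylphenoxy]acetate
Product: 13 methyl 2-[3,5-bis(benzyloxy)-2-hydroxyphenoxy]acetate, via aryl formate 12 (not isolated)
Conditions: mCPBA, NaHCO3, CH2Cl2, 0 → 25 °C; then K2CO3 (cat.), MeOH, 0 °C
Reagents that add atoms: 3-chloroperbenzoic acid OOC(=O)c1cccc(Cl)c1
Why: In this Dakin-type Baeyer–Villiger oxidation the trioxygenated aryl group migrates in preference to hydrogen, and brief methanolysis cleaves the formate without changing the methyl ester.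

Step 8
Reactants: 13 methyl 2-[3,5-bis(benzyloxy)-2-hydroxyphenoxy]acetate
Product: 14 methyl 2-[3,5-bis(benzyloxy)-2-(methoxymethoxy)phenoxy]acetate
Conditions: MOMCl, iPr2NEt, CH2Cl2, 0 → 25 °C (crude 13 used at once)
Reagents that add atoms: chloromethyl methyl ether COCCl
Why: Acetal protection of the G1 phenol prevents lactonisation onto the neighbouring ester and keeps G1 distinct from the later ring H hydroxyls.

Step 9
Reactants: 15 methyl acetoacetate; 14 methyl 2-[3,5-bis(benzyloxy)-2-(methoxymethoxy)phenoxy]acetate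
Product: 17 methyl 6-[3,5-bis(benzyloxy)-2-(methoxymethoxy)phenoxy]-3,5-dioxohexanoate, via acetoacetate dianion 16 (not isolated)
Conditions: 15 (2.5 equiv), LiN(iPr)2 (5 equiv), THF, −78 → 0 °C; then 14, −78 → 0 °C; aq. HCl
Reagents that add atoms: none
Why: Claisen-type acylation of the terminal carbon of the acetoacetate dianion by the activated aryloxyacetate, with excess dianion because the 3,5-dioxo ester formed is more acidic than the reagent.

Step 10
Reactants: 17 methyl 6-[3,5-bis(benzyloxy)-2-(methoxymethoxy)phenoxy]-3,5-dioxohexanoate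
Product: 19 2-[3,5-bis(benzyloxy)-2-(methoxymethoxy)phenoxy]benzene-1,3,5-triol, via trilithium trianion 18 (not isolated)
Conditions: LiN(iPr)2 (3.5 equiv), THF, −78 → 25 °C; aq. HCl
Reagents that add atoms: none
Why: The amide base removes a proton from each of C2, C4 and C6; the C6 carbanion, stabilised only by the C5 carbonyl and the aryloxy oxygen, adds to the ester carbon C1, methoxide leaves and the cyclohexane-1,3,5-trione tautomerises to the aromatic triol. The closest known reaction is the biomimetic Claisen (Dieckmann-type) cyclisation of 3,5-dioxo- and 3,5,7-trioxoalkanoates to phloroglucinols. Ring H, the only ring formed, closes in a 6-exo-trig (enolendo) mode that makes the H1–H2 bond with the G6–O–H1 ether already in place. No stereocentre is created. The step needs C-acylation to win over O-acylation to the 4-hydroxy-2-pyranone. This should be secured because the lithium-bound enolate oxygens are poor acyl acceptors, the terminal carbanion is the strongest nucleophile of the polyanion, only one carbocycle can form, and aromatisation makes that closure irreversible.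

Step 11
Reactants: 19 2-[3,5-bis(benzyloxy)-2-(methoxymethoxy)phenoxy]benzene-1,3,5-triol
Product: 20 1,5-bis(benzyloxy)-2-(methoxymethoxy)-3-[2,4,6-tris(benzyloxy)phenoxy]benzene
Conditions: BnBr (3.6 equiv), K2CO3, DMF, 25 °C, argon
Reagents that add atoms: benzyl bromide BrCc1ccccc1
Why: Williamson etherification of the three ring H phenols, where carbonate in a polar aprotic solvent favours O- over C-benzylation of the phloroglucinol nucleus.

Step 12
Reactants: 20 1,5-bis(benzyloxy)-2-(methoxymethoxy)-3-[2,4,6-tris(benzyloxy)phenoxy]benzene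
Product: 21 2,4-bis(benzyloxy)-6-[2,4,6-tris(benzyloxy)phenoxy]phenol
Conditions: HCl (cat.), MeOH/THF, 50 °C
Reagents that add atoms: none
Why: Acid-catalysed acetal exchange removes the MOM group as dimethoxymethane and leaves benzyl and diaryl ethers untouched.

Step 13
Reactants: 21 2,4-bis(benzyloxy)-6-[2,4,6-tris(benzyloxy)phenoxy]phenol; 4 2,4-bis(benzyloxy)-6-fluorobenzaldehyde
Product: 22 2,4-bis(benzyloxy)-6-{2,4-bis(benzyloxy)-6-[2,4,6-tris(benzyloxy)phenoxy]phenoxy}benzaldehyde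
Conditions: Cs2CO3, DMSO, 100 °C
Reagents that add atoms: none
Why: SNAr in which the hindered, electron-rich G1 phenoxide displaces fluoride activated by the ortho formyl group (both benzyloxy groups are meta to the C–F carbon), forming F6–O–G1 without a metal.

Step 14
Reactants: 22 (ring F aldehyde of the F–G–H triaryl diether)
Product: 24 2,4-bis(benzyloxy)-6-{2,4-bis(benzyloxy)-6-[2,4,6-tris(benzyloxy)phenoxy]phenoxy}phenol, via aryl formate 23 (not isolated)
Conditions: mCPBA, NaHCO3, CH2Cl2, 0 → 25 °C; then K2CO3 (cat.), MeOH, 0 °C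
Reagents that add atoms: 3-chloroperbenzoic acid OOC(=O)c1cccc(Cl)c1
Why: Dakin-type Baeyer–Villiger oxidation turns the formyl group on the trioxygenated ring F into the F1 phenol.

Step 15
Reactants: 24 (F1 phenol of the F–G–H triaryl diether)
Product: 25 2,4-bis(benzyloxy)-6-{2,4-bis(benzyloxy)-6-[2,4,6-tris(benzyloxy)phenoxy]phenoxy}phenyl trifluoromethanesulfonate
Conditions: Tf2O, pyridine, CH2Cl2, −20 → 0 °C
Reagents that add atoms: trifluoromethanesulfonic anhydride O=S(=O)(OS(=O)(=O)C(F)(F)F)C(F)(F)F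
Why: O-Sulfonylation of the phenol gives the aryl triflate that serves as the coupling handle at F1.

Step 16
Reactants: 26 2,3-dibromo-4-hydroxy-5-methoxybenzaldehyde (5,6-dibromovanillin)
Product: 27 2,3-dibromo-4,5-dihydroxybenzaldehyde
Conditions: BBr3, CH2Cl2, −78 → 25 °C; H2O
Reagents that add atoms: none
Why: Lewis-acid cleavage of the aryl methyl ether, the standard vanillin-to-catechol demethylation, leaves the aryl bromides and the aldehyde unchanged.

Step 17
Reactants: 27 2,3-dibromo-4,5-dihydroxybenzaldehyde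
Product: 28 2,3-dibromo-5-hydroxy-4-(methoxymethoxy)benzaldehyde
Conditions: MOMCl (1.05 equiv), K2CO3 (1.1 equiv), acetone, 0 °C
Reagents that add atoms: chloromethyl methyl ether COCCl
Why: The 4-hydroxyl, para to the formyl group and ortho to bromine, is much the more acidic and is alkylated selectively as its phenoxide, the usual regiochemistry of 3,4-dihydroxybenzaldehydes.

Step 18
Reactants: 28 2,3-dibromo-5-hydroxy-4-(methoxymethoxy)benzaldehyde
Product: 29 5-(benzyloxy)-2,3-dibromo-4-(methoxymethoxy)benzaldehyde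
Conditions: BnBr, K2CO3, DMF, 25 °C
Reagents that add atoms: benzyl bromide BrCc1ccccc1
Why: Williamson etherification of the remaining phenol, the future C3 oxygen.

Step 19
Reactants: 29 5-(benzyloxy)-2,3-dibromo-4-(methoxymethoxy)benzaldehyde
Product: 31 5-(benzyloxy)-2,3-dibromo-4-(methoxymethoxy)phenol, via aryl formate 30 (not isolated)
Conditions: mCPBA, NaHCO3, CH2Cl2, 25 °C; then K2CO3 (cat.), MeOH, 0 °C
Reagents that add atoms: 3-chloroperbenzoic acid OOC(=O)c1cccc(Cl)c1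
Why: Dakin-type Baeyer–Villiger oxidation with aryl migration assisted by the para acetal oxygen gives the C1 phenol next to the C6 bromide.

Step 20
Reactants: 31 5-(benzyloxy)-2,3-dibromo-4-(methoxymethoxy)phenol; 4 2,4-bis(benzyloxy)-6-fluorobenzaldehyde
Product: 32 2,4-bis(benzyloxy)-6-[5-(benzyloxy)-2,3-dibromo-4-(methoxymethoxy)phenoxy]benzaldehyde
Conditions: Cs2CO3, DMSO, 100 °C
Reagents that add atoms: none
Why: SNAr of the 2-bromophenoxide on the formyl-activated fluoride forms B6–O–C1, and the unactivated aryl bromides do not react.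

Step 21
Reactants: 32 (ring B aldehyde of the B–C diaryl ether)
Product: 34 2,4-bis(benzyloxy)-6-[5-(benzyloxy)-2,3-dibromo-4-(methoxymethoxy)phenoxy]phenol, via aryl formate 33 (not isolated)
Conditions: mCPBA, NaHCO3, CH2Cl2, 0 → 25 °C; then K2CO3 (cat.), MeOH, 0 °C
Reagents that add atoms: 3-chloroperbenzoic acid OOC(=O)c1cccc(Cl)c1
Why: Dakin-type Baeyer–Villiger oxidation of the only aldehyde present gives the B1 phenol.

Step 22
Reactants: 34 (B1 phenol); 35 [3,5-bis(benzyloxy)phenyl]boronic acid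
Product: 36 1,5-bis(benzyloxy)-2-[3,5-bis(benzyloxy)phenoxy]-3-[5-(benzyloxy)-2,3-dibromo-4-(methoxymethoxy)phenoxy]benzene
Conditions: 35 (2.5 equiv), Cu(OAc)2 (20 mol %), pyridine, 4 Å MS, CH2Cl2, O2 (1 atm), 25 °C
Reagents that add atoms: none
Why: Chan–Lam oxidative O-arylation works at room temperature for 2,6-disubstituted phenols and leaves the two aryl bromides intact, which an Ullmann coupling with an aryl halide would not.

Step 23
Reactants: 36 (A–B–C triaryl diether, MOM at C4)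
Product: 37 6-(benzyloxy)-4-{3,5-bis(benzyloxy)-2-[3,5-bis(benzyloxy)phenoxy]phenoxy}-2,3-dibromophenol
Conditions: HCl (cat.), MeOH/THF, 50 °C
Reagents that add atoms: none
Why: Acid-catalysed acetal exchange frees the C4 phenol while benzyl ethers, diaryl ethers and aryl bromides stay.

Step 24
Reactants: 37 (C4 phenol); 7 4,6-bis(benzyloxy)-2-fluorobenzene-1,3-dicarbaldehyde
Product: 38 4,6-bis(benzyloxy)-2-[6-(benzyloxy)-4-{3,5-bis(benzyloxy)-2-[3,5-bis(benzyloxy)phenoxy]phenoxy}-2,3-dibromophenoxy]benzene-1,3-dicarbaldehyde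
Conditions: K2CO3, DMF, 60 °C
Reagents that add atoms: none
Why: SNAr on a fluoride flanked by two formyl groups is doubly activated, so the hindered C4 phenoxide should substitute under mild conditions to form C4–O–D6 with a symmetric ring D.

Step 25
Reactants: 38 (ring D dialdehyde)
Product: 40 4,6-bis(benzyloxy)-2-[6-(benzyloxy)-4-{3,5-bis(benzyloxy)-2-[3,5-bis(benzyloxy)phenoxy]phenoxy}-2,3-dibromophenoxy]benzene-1,3-diol, via bis(formate) 39 (not isolated)
Conditions: mCPBA (3 equiv), NaHCO3, CH2Cl2, 0 → 25 °C; then K2CO3 (cat.), degassed MeOH, 0 °C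
Reagents that add atoms: 3-chloroperbenzoic acid OOC(=O)c1cccc(Cl)c1
Why: Twofold Dakin-type Baeyer–Villiger oxidation, each formyl group lying on a carbon with two ortho and one para oxygen, gives the two equivalent ring D phenols.

Step 26
Reactants: 40 (ring D diol with the C5 and C6 bromides)
Product: 41 2,4,9-tris(benzyloxy)-7-{3,5-bis(benzyloxy)-2-[3,5-bis(benzyloxy)phenoxy]phenoxy}-6-bromodibenzo[b,e][1,4]dioxin-1-ol (Br at C6, free OH at D5)
Conditions: CuI (20 mol %), N,N-dimethylglycine (40 mol %), Cs2CO3, 1,4-dioxane, 100 °C, 0.01 M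
Reagents that add atoms: none
Why: In this intramolecular Ullmann C–O coupling either of the two equivalent ring D phenoxides displaces the C5 bromide in a six-membered closure (the C6 bromide would need a seven-membered ring), so ring D is desymmetrised without a regiochemical choice and the other hydroxyl remains as D5–OH.

Step 27
Reactants: 41 (dibenzodioxin phenol); 4 2,4-bis(benzyloxy)-6-fluorobenzaldehyde
Product: 42 2,4-bis(benzyloxy)-6-[(2,4,9-tris(benzyloxy)-7-{3,5-bis(benzyloxy)-2-[3,5-bis(benzyloxy)phenoxy]phenoxy}-6-bromodibenzo[b,e][1,4]dioxin-1-yl)oxy]benzaldehyde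
Conditions: Cs2CO3, DMSO, 100 °C
Reagents that add atoms: none
Why: SNAr of the D5 phenoxide on the formyl-activated fluoride forms D5–O–E1, and the electron-rich C6 bromide is not touched.

Step 28
Reactants: 42 (ring E aldehyde with the C6 bromide)
Product: 43 left-half aldehyde: benzofuro[3,2-a]dibenzo[b,e][1,4]dioxin core (rings B, C, D) with 3,5-bis(benzyloxy)phenoxy (ring A) on B1, OBn on B2, B4, C3, D2 and D4, and 3,5-bis(benzyloxy)-2-formylphenoxy (ring E) on D5
Conditions: Pd(OAc)2 (10 mol %), PCy3·HBF4 (20 mol %), K2CO3, DMA, 130 °C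
Reagents that add atoms: none
Why: Palladium-catalysed intramolecular direct arylation of a 2-bromodiaryl ether to a dibenzofuran, with oxidative addition at C6–Br and concerted metalation–deprotonation at B5, the only C–H ortho to the bridging oxygen on ring B; no benzyloxy group sits next to C6, so closure onto a benzyl ring is not available.

Step 29
Reactants: 43 (left-half aldehyde)
Product: 45 left-half phenol (E6–OH in place of the formyl group of 43), via aryl formate 44 (not isolated)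
Conditions: mCPBA (1.2 equiv), NaHCO3, CH2Cl2, 0 °C; then K2CO3 (cat.), MeOH, 0 °C
Reagents that add atoms: 3-chloroperbenzoic acid OOC(=O)c1cccc(Cl)c1
Why: Dakin-type Baeyer–Villiger oxidation of the ring E aldehyde, run cold with a small excess of peracid to spare the electron-rich core.

Step 30
Reactants: 45 (left-half phenol)
Product: 46 left-half triflate (E6–OTf)
Conditions: Tf2O, pyridine, CH2Cl2, −20 → 0 °C
Reagents that add atoms: trifluoromethanesulfonic anhydride O=S(=O)(OS(=O)(=O)C(F)(F)F)C(F)(F)F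
Why: O-Sulfonylation of the phenol gives the coupling handle at E6.

Step 31
Reactants: 25 right-half triflate
Product: 47 right-half pinacol boronate (F1–Bpin)
Conditions: B2pin2, Pd2(dba)3 (2.5 mol %), SPhos (10 mol %), KOAc, 1,4-dioxane, 90 °C
Reagents that add atoms: bis(pinacolato)diboron CC1(C)OB(OC1(C)C)B1OC(C)(C)C(C)(C)O1
Why: Miyaura borylation of an aryl triflate, for which a bulky electron-rich biarylphosphine is known to handle di-ortho-oxygenated substrates.

Step 32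
Reactants: 47 right-half pinacol boronate; 46 left-half triflate
Product: 48 hexadeca-O-benzyl ether of the target
Conditions: Pd(OAc)2 (10 mol %), SPhos (20 mol %), K3PO4, toluene/H2O (10:1), 100 °C
Reagents that add atoms: none
Why: Suzuki–Miyaura coupling with a dialkylbiarylphosphine ligand is the established way to tetra-ortho-substituted biaryls and forms E6–F1 without control of the axis.

Step 33
Reactants: 48 hexadeca-O-benzyl ether of the target
Product: 49 CNP0192765.0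
Conditions: H2 (1 atm), Pd(OH)2/C, THF/MeOH, 25 °C; filtration under argon
Reagents that add atoms: none
Why: Hydrogenolysis cleaves all sixteen benzyl ethers, while diaryl ethers, the dioxin, the furan and the biaryl are inert.

**Compound list**
1 | 5-fluorobenzene-1,3-diol | Oc1cc(O)cc(F)c1 | starting material
2 | 1,3-bis(benzyloxy)-5-fluorobenzene | Fc1cc(OCc7ccccc7)cc(OCc7ccccc7)c1 | intermediate
3 | N-{[2,4-bis(benzyloxy)-6-fluorophenyl]methylidene}-N-methylmethanaminium chloride | C[N+](C)=Cc1c(F)cc(OCc7ccccc7)cc1OCc7ccccc7.[Cl-] | intermediate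
4 | 2,4-bis(benzyloxy)-6-fluorobenzaldehyde | O=Cc1c(F)cc(OCc7ccccc7)cc1OCc7ccccc7 | intermediate
5 | 1,5-bis(benzyloxy)-2,4-dibromo-3-fluorobenzene | Fc1c(Br)c(OCc7ccccc7)cc(OCc7ccccc7)c1Br | intermediate
6 | [4,6-bis(benzyloxy)-2-fluoro-1,3-phenylene]dilithium | [Li]c1c(F)c([Li])c(OCc7ccccc7)cc1OCc7ccccc7 | intermediate
7 | 4,6-bis(benzyloxy)-2-fluorobenzene-1,3-dicarbaldehyde | O=Cc1c(F)c(C=O)c(OCc7ccccc7)cc1OCc7ccccc7 | intermediate
8 | 2,4,6-trihydroxybenzaldehyde | O=Cc1c(O)cc(O)cc1O | starting material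
9 | 2,4-bis(benzyloxy)-6-hydroxybenzaldehyde | O=Cc1c(O)cc(OCc7ccccc7)cc1OCc7ccccc7 | intermediate
10 | methyl bromoacetate | COC(=O)CBr | starting material
11 | methyl 2-[3,5-bis(benzyloxy)-2-formylphenoxy]acetate | COC(=O)COc1cc(OCc7ccccc7)cc(OCc7ccccc7)c1C=O | intermediate
12 | methyl 2-[3,5-bis(benzyloxy)-2-(formyloxy)phenoxy]acetate | COC(=O)COc1cc(OCc7ccccc7)cc(OCc7ccccc7)c1OC=O | intermediate
13 | methyl 2-[3,5-bis(benzyloxy)-2-hydroxyphenoxy]acetate | COC(=O)COc1cc(OCc7ccccc7)cc(OCc7ccccc7)c1O | intermediate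
14 | methyl 2-[3,5-bis(benzyloxy)-2-(methoxymethoxy)phenoxy]acetate | COC(=O)COc1cc(OCc7ccccc7)cc(OCc7ccccc7)c1OCOC | intermediate
15 | methyl acetoacetate | COC(=O)CC(C)=O | starting material
16 | dilithium dianion of methyl acetoacetate | [Li+].[Li+].[CH2-]C(=O)[CH-]C(=O)OC | intermediate
17 | methyl 6-[3,5-bis(benzyloxy)-2-(methoxymethoxy)phenoxy]-3,5-dioxohexanoate | COC(=O)CC(=O)CC(=O)COc1cc(OCc7ccccc7)cc(OCc7ccccc7)c1OCOC | intermediate
18 | trilithium trianion of 17 | [Li+].[Li+].[Li+].COC(=O)[CH-]C(=O)[CH-]C(=O)[CH-]Oc1cc(OCc7ccccc7)cc(OCc7ccccc7)c1OCOC | intermediate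
19 | 2-[3,5-bis(benzyloxy)-2-(methoxymethoxy)phenoxy]benzene-1,3,5-triol | COCOc1c(OCc7ccccc7)cc(OCc7ccccc7)cc1Oc1c(O)cc(O)cc1O | intermediate
20 | 1,5-bis(benzyloxy)-2-(methoxymethoxy)-3-[2,4,6-tris(benzyloxy)phenoxy]benzene | COCOc1c(OCc7ccccc7)cc(OCc7ccccc7)cc1Oc1c(OCc7ccccc7)cc(OCc7ccccc7)cc1OCc7ccccc7 | intermediate
21 | 2,4-bis(benzyloxy)-6-[2,4,6-tris(benzyloxy)phenoxy]phenol | Oc1c(OCc7ccccc7)cc(OCc7ccccc7)cc1Oc1c(OCc7ccccc7)cc(OCc7ccccc7)cc1OCc7ccccc7 | intermediate
22 | 2,4-bis(benzyloxy)-6-{2,4-bis(benzyloxy)-6-[2,4,6-tris(benzyloxy)phenoxy]phenoxy}benzaldehyde | O=Cc1c(Oc2c(OCc7ccccc7)cc(OCc7ccccc7)cc2Oc2c(OCc7ccccc7)cc(OCc7ccccc7)cc2OCc7ccccc7)cc(OCc7ccccc7)cc1OCc7ccccc7 | intermediate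
23 | 2,4-bis(benzyloxy)-6-{2,4-bis(benzyloxy)-6-[2,4,6-tris(benzyloxy)phenoxy]phenoxy}phenyl formate | O=COc1c(Oc2c(OCc7ccccc7)cc(OCc7ccccc7)cc2Oc2c(OCc7ccccc7)cc(OCc7ccccc7)cc2OCc7ccccc7)cc(OCc7ccccc7)cc1OCc7ccccc7 | intermediate
24 | 2,4-bis(benzyloxy)-6-{2,4-bis(benzyloxy)-6-[2,4,6-tris(benzyloxy)phenoxy]phenoxy}phenol | Oc1c(Oc2c(OCc7ccccc7)cc(OCc7ccccc7)cc2Oc2c(OCc7ccccc7)cc(OCc7ccccc7)cc2OCc7ccccc7)cc(OCc7ccccc7)cc1OCc7ccccc7 | intermediate
25 | 2,4-bis(benzyloxy)-6-{2,4-bis(benzyloxy)-6-[2,4,6-tris(benzyloxy)phenoxy]phenoxy}phenyl trifluoromethanesulfonate | O=S(=O)(Oc1c(Oc2c(OCc7ccccc7)cc(OCc7ccccc7)cc2Oc2c(OCc7ccccc7)cc(OCc7ccccc7)cc2OCc7ccccc7)cc(OCc7ccccc7)cc1OCc7ccccc7)C(F)(F)F | intermediate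
26 | 2,3-dibromo-4-hydroxy-5-methoxybenzaldehyde | COc1cc(C=O)c(Br)c(Br)c1O | starting material
27 | 2,3-dibromo-4,5-dihydroxybenzaldehyde | O=Cc1cc(O)c(O)c(Br)c1Br | intermediate
28 | 2,3-dibromo-5-hydroxy-4-(methoxymethoxy)benzaldehyde | COCOc1c(O)cc(C=O)c(Br)c1Br | intermediate
29 | 5-(benzyloxy)-2,3-dibromo-4-(methoxymethoxy)benzaldehyde | COCOc1c(OCc7ccccc7)cc(C=O)c(Br)c1Br | intermediate
30 | 5-(benzyloxy)-2,3-dibromo-4-(methoxymethoxy)phenyl formate | COCOc1c(OCc7ccccc7)cc(OC=O)c(Br)c1Br | intermediate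
31 | 5-(benzyloxy)-2,3-dibromo-4-(methoxymethoxy)phenol | COCOc1c(OCc7ccccc7)cc(O)c(Br)c1Br | intermediate
32 | 2,4-bis(benzyloxy)-6-[5-(benzyloxy)-2,3-dibromo-4-(methoxymethoxy)phenoxy]benzaldehyde | O=Cc1c(Oc2cc(OCc7ccccc7)c(OCOC)c(Br)c2Br)cc(OCc7ccccc7)cc1OCc7ccccc7 | intermediate
33 | 2,4-bis(benzyloxy)-6-[5-(benzyloxy)-2,3-dibromo-4-(methoxymethoxy)phenoxy]phenyl formate | O=COc1c(Oc2cc(OCc7ccccc7)c(OCOC)c(Br)c2Br)cc(OCc7ccccc7)cc1OCc7ccccc7 | intermediate
34 | 2,4-bis(benzyloxy)-6-[5-(benzyloxy)-2,3-dibromo-4-(methoxymethoxy)phenoxy]phenol | Oc1c(Oc2cc(OCc7ccccc7)c(OCOC)c(Br)c2Br)cc(OCc7ccccc7)cc1OCc7ccccc7 | intermediate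
35 | [3,5-bis(benzyloxy)phenyl]boronic acid | OB(O)c1cc(OCc7ccccc7)cc(OCc7ccccc7)c1 | starting material
36 | 1,5-bis(benzyloxy)-2-[3,5-bis(benzyloxy)phenoxy]-3-[5-(benzyloxy)-2,3-dibromo-4-(methoxymethoxy)phenoxy]benzene | COCOc1c(OCc7ccccc7)cc(Oc2cc(OCc7ccccc7)cc(OCc7ccccc7)c2Oc2cc(OCc7ccccc7)cc(OCc7ccccc7)c2)c(Br)c1Br | intermediate
37 | 6-(benzyloxy)-4-{3,5-bis(benzyloxy)-2-[3,5-bis(benzyloxy)phenoxy]phenoxy}-2,3-dibromophenol | Oc1c(OCc7ccccc7)cc(Oc2cc(OCc7ccccc7)cc(OCc7ccccc7)c2Oc2cc(OCc7ccccc7)cc(OCc7ccccc7)c2)c(Br)c1Br | intermediate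
38 | 4,6-bis(benzyloxy)-2-[6-(benzyloxy)-4-{3,5-bis(benzyloxy)-2-[3,5-bis(benzyloxy)phenoxy]phenoxy}-2,3-dibromophenoxy]benzene-1,3-dicarbaldehyde | O=Cc1c(OCc7ccccc7)cc(OCc7ccccc7)c(C=O)c1Oc1c(OCc7ccccc7)cc(Oc2cc(OCc7ccccc7)cc(OCc7ccccc7)c2Oc2cc(OCc7ccccc7)cc(OCc7ccccc7)c2)c(Br)c1Br | intermediate
39 | bis(formate) of diol 40 | O=COc1c(OCc7ccccc7)cc(OCc7ccccc7)c(OC=O)c1Oc1c(OCc7ccccc7)cc(Oc2cc(OCc7ccccc7)cc(OCc7ccccc7)c2Oc2cc(OCc7ccccc7)cc(OCc7ccccc7)c2)c(Br)c1Br | intermediate
40 | 4,6-bis(benzyloxy)-2-[6-(benzyloxy)-4-{3,5-bis(benzyloxy)-2-[3,5-bis(benzyloxy)phenoxy]phenoxy}-2,3-dibromophenoxy]benzene-1,3-diol | Oc1c(OCc7ccccc7)cc(OCc7ccccc7)c(O)c1Oc1c(OCc7ccccc7)cc(Oc2cc(OCc7ccccc7)cc(OCc7ccccc7)c2Oc2cc(OCc7ccccc7)cc(OCc7ccccc7)c2)c(Br)c1Br | intermediate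
41 | 2,4,9-tris(benzyloxy)-7-{3,5-bis(benzyloxy)-2-[3,5-bis(benzyloxy)phenoxy]phenoxy}-6-bromodibenzo[b,e][1,4]dioxin-1-ol | Oc1c(OCc7ccccc7)cc(OCc7ccccc7)c2Oc3c(Br)c(Oc4cc(OCc7ccccc7)cc(OCc7ccccc7)c4Oc4cc(OCc7ccccc7)cc(OCc7ccccc7)c4)cc(OCc7ccccc7)c3Oc12 | intermediate
42 | 2,4-bis(benzyloxy)-6-[(2,4,9-tris(benzyloxy)-7-{3,5-bis(benzyloxy)-2-[3,5-bis(benzyloxy)phenoxy]phenoxy}-6-bromodibenzo[b,e][1,4]dioxin-1-yl)oxy]benzaldehyde | O=Cc5c(OCc7ccccc7)cc(OCc7ccccc7)cc5Oc1c(OCc7ccccc7)cc(OCc7ccccc7)c2Oc3c(Br)c(Oc4cc(OCc7ccccc7)cc(OCc7ccccc7)c4Oc4cc(OCc7ccccc7)cc(OCc7ccccc7)c4)cc(OCc7ccccc7)c3Oc12 | intermediate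
43 | left-half aldehyde (rings A–E, nine benzyl ethers, formyl at E6) | O(Cc7ccccc7)c1cc(OCc7ccccc7)cc(Oc2c(OCc7ccccc7)cc(OCc7ccccc7)c3c2oc2cc(OCc7ccccc7)c4c(c23)Oc2c(OCc7ccccc7)cc(OCc7ccccc7)c(Oc5cc(OCc7ccccc7)cc(OCc7ccccc7)c5C=O)c2O4)c1 | intermediate
44 | left-half aryl formate (formyloxy at E6) | O(Cc7ccccc7)c1cc(OCc7ccccc7)cc(Oc2c(OCc7ccccc7)cc(OCc7ccccc7)c3c2oc2cc(OCc7ccccc7)c4c(c23)Oc2c(OCc7ccccc7)cc(OCc7ccccc7)c(Oc5cc(OCc7ccccc7)cc(OCc7ccccc7)c5OC=O)c2O4)c1 | intermediate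
45 | left-half phenol (OH at E6) | O(Cc7ccccc7)c1cc(OCc7ccccc7)cc(Oc2c(OCc7ccccc7)cc(OCc7ccccc7)c3c2oc2cc(OCc7ccccc7)c4c(c23)Oc2c(OCc7ccccc7)cc(OCc7ccccc7)c(Oc5cc(OCc7ccccc7)cc(OCc7ccccc7)c5O)c2O4)c1 | intermediate
46 | left-half triflate (OTf at E6) | O(Cc7ccccc7)c1cc(OCc7ccccc7)cc(Oc2c(OCc7ccccc7)cc(OCc7ccccc7)c3c2oc2cc(OCc7ccccc7)c4c(c23)Oc2c(OCc7ccccc7)cc(OCc7ccccc7)c(Oc5cc(OCc7ccccc7)cc(OCc7ccccc7)c5OS(=O)(=O)C(F)(F)F)c2O4)c1 | intermediate
47 | right-half pinacol boronate (Bpin at F1 in place of the triflate of 25) | CC1(C)OB(OC1(C)C)c1c(Oc2c(OCc7ccccc7)cc(OCc7ccccc7)cc2Oc2c(OCc7ccccc7)cc(OCc7ccccc7)cc2OCc7ccccc7)cc(OCc7ccccc7)cc1OCc7ccccc7 | intermediate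
48 | hexadeca-O-benzyl ether of the target | O(Cc7ccccc7)c1cc(OCc7ccccc7)cc(Oc2c(OCc7ccccc7)cc(OCc7ccccc7)c3c2oc2cc(OCc7ccccc7)c4c(c23)Oc2c(OCc7ccccc7)cc(OCc7ccccc7)c(Oc5cc(OCc7ccccc7)cc(OCc7ccccc7)c5-c5c(OCc7ccccc7)cc(OCc7ccccc7)cc5Oc5c(OCc7ccccc7)cc(OCc7ccccc7)cc5Oc5c(OCc7ccccc7)cc(OCc7ccccc7)cc5OCc7ccccc7)c2O4)c1 | intermediate
49 | CNP0192765.0 (hexadecahydroxy octacyclic phlorotannin) | Oc1cc(O)cc(Oc2c(O)cc(O)c3c2oc2cc(O)c4c(c23)Oc2c(O)cc(O)c(Oc3cc(O)cc(O)c3-c3c(O)cc(O)cc3Oc3c(O)cc(O)cc3Oc3c(O)cc(O)cc3O)c2O4)c1 | target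

**Totals**
Total step count: 33.
Longest linear sequence: 17 steps (16–30, 32, 33, starting from 26).

**Steps most likely to fail**

Step 10. The cyclisation may stall because the ester is held as its enolate in the polyanion, or the enolate oxygen may acylate first and give the 4-hydroxy-2-pyranone lactone instead of the carbocycle. The fallback makes the G6–O–H1 ether by substitution instead of ring construction. It sets out from 8 and 4 and returns at 21. Exhaustive benzylation of 8 (BnBr, K2CO3, DMF, 60 °C) would give 2,4,6-tris(benzyloxy)benzaldehyde F1. Baeyer–Villiger oxidation with mCPBA to 2,4,6-tris(benzyloxy)phenyl formate F2 and methanolysis would give 2,4,6-tris(benzyloxy)phenol F3. SNAr of F3 on fluoroaldehyde 4 (Cs2CO3, DMSO, 100 °C) would give 2,4-bis(benzyloxy)-6-[2,4,6-tris(benzyloxy)phenoxy]benzaldehyde F4. Dakin oxidation of F4 through 2,4-bis(benzyloxy)-6-[2,4,6-tris(benzyloxy)phenoxy]phenyl formate F5 would deliver phenol 21 and rejoin the route at step 13.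

Step 32. Transmetalation of the di-ortho-oxygenated boronate onto a hindered arylpalladium may be slower than protodeboronation, and the triflate may hydrolyse under the aqueous base. The fallback avoids boron. It sets out from aldehyde 43 and triflate 25 and returns at 48. Chlorite oxidation of 43 (NaClO2, NaH2PO4, 2-methyl-2-butene, t-BuOH/H2O) would give the left-half carboxylic acid F6, a 2,6-dioxygenated benzoic acid. Its silver-mediated, palladium-catalysed decarboxylative cross-coupling with 25 (PdCl2, PPh3, Ag2CO3, NMP, 130 °C) would form the E6–F1 bond and give 48 directly.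

Step 4. The aryllithium next to fluorine may lose LiF to an aryne, or the second bromine–lithium exchange may remain incomplete and leave a monoaldehyde. The fallback formylates the free resorcinol instead. It sets out from 1 and returns at 7. Twofold Duff formylation of 1 ((CH2)6N4, CF3CO2H, 90 °C; then aq. HCl) at the two carbons flanking fluorine would give 2-fluoro-4,6-dihydroxybenzene-1,3-dicarbaldehyde F7. Benzylation of F7 (BnBr, K2CO3, DMF, 25 °C) would give 7.

**Further compounds**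
F1 | step 10 | 2,4,6-tris(benzyloxy)benzaldehyde | O=Cc1c(OCc7ccccc7)cc(OCc7ccccc7)cc1OCc7ccccc7
F2 | step 10 | 2,4,6-tris(benzyloxy)phenyl formate | O=COc1c(OCc7ccccc7)cc(OCc7ccccc7)cc1OCc7ccccc7
F3 | step 10 | 2,4,6-tris(benzyloxy)phenol | Oc1c(OCc7ccccc7)cc(OCc7ccccc7)cc1OCc7ccccc7
F4 | step 10 | 2,4-bis(benzyloxy)-6-[2,4,6-tris(benzyloxy)phenoxy]benzaldehyde | O=Cc1c(Oc2c(OCc7ccccc7)cc(OCc7ccccc7)cc2OCc7ccccc7)cc(OCc7ccccc7)cc1OCc7ccccc7
F5 | step 10 | 2,4-bis(benzyloxy)-6-[2,4,6-tris(benzyloxy)phenoxy]phenyl formate | O=COc1c(Oc2c(OCc7ccccc7)cc(OCc7ccccc7)cc2OCc7ccccc7)cc(OCc7ccccc7)cc1OCc7ccccc7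
F6 | step 32 | left-half carboxylic acid (CO2H at E6 in place of the formyl group of 43) | O(Cc7ccccc7)c1cc(OCc7ccccc7)cc(Oc2c(OCc7ccccc7)cc(OCc7ccccc7)c3c2oc2cc(OCc7ccccc7)c4c(c23)Oc2c(OCc7ccccc7)cc(OCc7ccccc7)c(Oc5cc(OCc7ccccc7)cc(OCc7ccccc7)c5C(=O)O)c2O4)c1
F7 | step 4 | 2-fluoro-4,6-dihydroxybenzene-1,3-dicarbaldehyde | O=Cc1c(O)cc(O)c(C=O)c1F
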